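**Retrosynthetic overview**
- Target ⇐ fluoride desilylation ⇐ Z-alkene by semi-hydrogenation of a 22-membered cycloalkyne ⇐ ring-closing alkyne metathesis of an open diyne (macrocycle closed last).
- (R)-Benzylic carbinol ⇐ anti-selective Evans–Tishchenko reduction of a β-hydroxy aryl ketone whose (S)-carbinol is bought in (S)-epichlorohydrin; the relay oxygen then leaves as its toluate (SmI2).
- β-Hydroxy ketone ⇐ lithiated aryl dithiane + (S)-2-(hept-5-ynyl)oxirane.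
- Ring A together with the diaryl ether ⇐ key step: benzannulation of a 3-alkylcyclobutenone with the aryl ynol ether of ring B (4π opening, [2+2], 4π opening, 6π electrocyclization).
- Ring B ⇐ syringaldehyde. Ring order: ring B bought, ring A by benzannulation, macrocycle by alkyne metathesis.

Assumption: 1-propynyllithium, 3-ethoxycyclobut-2-en-1-one and 6-chlorohex-2-yne are catalogue items. TBS = tert-butyldimethylsilyl; TBSO = its ether.

**Step 1**
Reactants: 1 syringaldehyde (4-hydroxy-3,5-dimethoxybenzaldehyde)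
Product: 2 4-[(E)-1,2-dichloroethenyloxy]-3,5-dimethoxybenzaldehyde
Conditions: Cl2C=CHCl (2 equiv), K2CO3, DMF, 70 °C
Reagents that add atoms: trichloroethylene (ClC=C(Cl)Cl)
Why: Carbonate eliminates HCl from trichloroethylene to dichloroacetylene, to which the phenoxide adds anti (nucleophilic addition to a haloalkyne) to give the (E)-dichlorovinyl ether, the aldehyde being inert.

**Step 2**
Reactants: 2 4-[(E)-1,2-dichloroethenyloxy]-3,5-dimethoxybenzaldehyde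
Product: 4 2-[(E)-1,2-dichloroethenyloxy]-5-(1,3-dithian-2-yl)benzene-1,3-diol, via dihydroxy aldehyde 3 (not isolated)
Conditions: BBr3 (3.5 equiv), CH2Cl2, −78 → 0 °C; then HS(CH2)3SH, 0 °C → rt; H2O work-up
Reagents that add atoms: propane-1,3-dithiol (SCCCS)
Why: Lewis-acid ether cleavage (bromide attacks the methyl groups; the electron-poor vinyl ether has no cleavable sp3 C–O bond) followed by boron-halide-promoted dithioacetalization in the same flask.

**Step 3**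
Reactants: 4 2-[(E)-1,2-dichloroethenyloxy]-5-(1,3-dithian-2-yl)benzene-1,3-diol
Product: 5 2-{4-[(E)-1,2-dichloroethenyloxy]-3,5-bis(TBSO)phenyl}-1,3-dithiane
Conditions: TBSCl (2.5 equiv), imidazole, DMF, rt
Reagents that add atoms: tert-butyldimethylsilyl chloride (CC(C)(C)[Si](C)(C)Cl)
Why: Standard phenol silylation; the silyl ethers survive every later step and come off with fluoride without acid.

**Step 4**
Reactants: 5 2-{4-[(E)-1,2-dichloroethenyloxy]-3,5-bis(TBSO)phenyl}-1,3-dithiane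
Product: 8 2-[4-(ethynyloxy)-3,5-bis(TBSO)phenyl]-1,3-dithiane, via chloroethynyl ether 6 (not isolated), via dilithio acetylide 7 (not isolated)
Conditions: n-BuLi (3.3 equiv), THF, −78 → −40 °C; sat. NH4Cl, −78 °C; used crude
Reagents that add atoms: none
Why: Greene ynol ether synthesis (deprotonation and β-elimination to the chloroalkyne, then Cl–Li exchange); the dithiane C–H is lithiated too and both carbanions are protonated on quench.

**Step 5**
Reactants: 9 1-propynyllithium; 10 1-bromo-5-chloropentane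
Product: 11 8-chlorooct-2-yne
Conditions: THF/DMPU, 0 °C → rt
Reagents that add atoms: none
Why: SN2 alkylation of the acetylide, selective for the C–Br end.

**Step 6**
Reactants: 11 8-chlorooct-2-yne; 12 3-ethoxycyclobut-2-en-1-one
Product: 15 3-(oct-6-yn-1-yl)cyclobut-2-en-1-one, via Grignard reagent 13 (not isolated), via magnesium alkoxide 14 (not isolated)
Conditions: Mg, THF, reflux; 12, THF, −78 °C; 1 M HCl, 0 °C
Reagents that add atoms: water (O)
Why: 1,2-Addition of the Grignard reagent to the vinylogous ester and acid hydrolysis with 1,3-carbonyl transposition (Stork–Danheiser type) give the 3-alkylcyclobutenone.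

**Step 7**
Reactants: 8 2-[4-(ethynyloxy)-3,5-bis(TBSO)phenyl]-1,3-dithiane; 15 3-(oct-6-yn-1-yl)cyclobut-2-en-1-one
Product: 21 2-{4-[3-(TBSO)-5-(oct-6-yn-1-yl)phenoxy]-3,5-bis(TBSO)phenyl}-1,3-dithiane, via vinylketene 16 (not isolated), via vinylcyclobutenone 17 (not isolated), via dienylketene 18 (not isolated), via cyclohexadienone 19 (not isolated), via phenol 20 (not isolated)
Conditions: 15 (1.3 equiv), PhMe, 80 °C, 36 h; then TBSCl, imidazole, DMF, rt
Reagents that add atoms: tert-butyldimethylsilyl chloride (CC(C)(C)[Si](C)(C)Cl)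
Why: Danheiser benzannulation: 4π electrocyclic opening of 15, regioselective [2+2] cycloaddition of the vinylketene with the ynol ether (ketene carbonyl carbon to the terminal alkyne carbon), 4π opening, 6π electrocyclization and tautomerization build ring A with OH, OAr and alkyl mutually meta, and the phenol is silylated in the same flask.

**Step 8**
Reactants: 22 6-chlorohex-2-yne; 23 (S)-epichlorohydrin
Product: 26 (S)-2-(hept-5-yn-1-yl)oxirane, via Grignard reagent 24 (not isolated), via chlorohydrin 25 (not isolated)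
Conditions: Mg, THF; 23, CuI (10 mol %), THF, −40 °C; aq. NH4Cl; then NaOH (aq.), Et2O, rt
Reagents that add atoms: none
Why: Copper-catalysed Grignard opening at the epoxide CH2 and Williamson closure onto CH2Cl; the stereocenter is bought in 23 and no bond to it is touched, so it stays (S).

**Step 9**
Reactants: 21 2-{4-[3-(TBSO)-5-(oct-6-yn-1-yl)phenoxy]-3,5-bis(TBSO)phenyl}-1,3-dithiane; 26 (S)-2-(hept-5-yn-1-yl)oxirane
Product: 28 (2S)-1-(2-{4-[3-(TBSO)-5-(oct-6-yn-1-yl)phenoxy]-3,5-bis(TBSO)phenyl}-1,3-dithian-2-yl)non-7-yn-2-ol, via lithiodithiane 27 (not isolated)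
Conditions: n-BuLi (1.1 equiv), THF, −78 → −20 °C; 26, DMPU, −20 → 0 °C; aq. NH4Cl
Reagents that add atoms: none
Why: Corey–Seebach umpolung: the acyl-anion equivalent opens the epoxide by SN2 at its CH2, leaving the (S)-carbinol untouched.

**Step 10**
Reactants: 28 (2S)-1-(2-{4-[3-(TBSO)-5-(oct-6-yn-1-yl)phenoxy]-3,5-bis(TBSO)phenyl}-1,3-dithian-2-yl)non-7-yn-2-ol
Product: 29 (3S)-3-hydroxy-1-{4-[3-(TBSO)-5-(oct-6-yn-1-yl)phenoxy]-3,5-bis(TBSO)phenyl}dec-8-yn-1-one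
Conditions: MeI, CaCO3, MeCN/H2O (9:1), 45 °C
Reagents that add atoms: water (O)
Why: S-Methylation and hydrolysis unmask the aryl ketone under near-neutral, non-oxidizing conditions that spare the aldol, silyl ethers and alkynes.

**Step 11**
Reactants: 29 (3S)-3-hydroxy-1-{4-[3-(TBSO)-5-(oct-6-yn-1-yl)phenoxy]-3,5-bis(TBSO)phenyl}dec-8-yn-1-one
Product: 31 (1R,3S)-1-hydroxy-1-{4-[3-(TBSO)-5-(oct-6-yn-1-yl)phenoxy]-3,5-bis(TBSO)phenyl}dec-8-yn-3-yl 4-methylbenzoate, via hemiacetal 30 (not isolated)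
Conditions: 4-MeC6H4CHO (6 equiv), SmI2 (0.3 equiv), THF, −10 °C
Reagents that add atoms: 4-methylbenzaldehyde (Cc1ccc(C=O)cc1)
Why: Evans–Tishchenko reduction: hydride passes intramolecularly from the samarium-bound hemiacetal to the ketone through a chair transition state, giving the 1,3-anti product, so the bought (3S) center sets (1R); C1–OH is left free and the C3 oxygen is acylated.

**Step 12**
Reactants: 31 (1R,3S)-1-hydroxy-1-{4-[3-(TBSO)-5-(oct-6-yn-1-yl)phenoxy]-3,5-bis(TBSO)phenyl}dec-8-yn-3-yl 4-methylbenzoate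
Product: 32 (1R,3S)-1-(TBSO)-1-{4-[3-(TBSO)-5-(oct-6-yn-1-yl)phenoxy]-3,5-bis(TBSO)phenyl}dec-8-yn-3-yl 4-methylbenzoate
Conditions: TBSOTf, 2,6-lutidine, CH2Cl2, −78 → 0 °C
Reagents that add atoms: tert-butyldimethylsilyl triflate (CC(C)(C)[Si](C)(C)OS(=O)(=O)C(F)(F)F)
Why: Silylation under non-basic conditions blocks acyl migration to the benzylic oxygen and removes the last protic group before the electron-transfer and metathesis steps.

**Step 13**
Reactants: 32 (1R,3S)-1-(TBSO)-1-{4-[3-(TBSO)-5-(oct-6-yn-1-yl)phenoxy]-3,5-bis(TBSO)phenyl}dec-8-yn-3-yl 4-methylbenzoate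
Product: 33 (1R)-1-(TBSO)-1-{4-[3-(TBSO)-5-(oct-6-yn-1-yl)phenoxy]-3,5-bis(TBSO)phenyl}dec-8-yne
Conditions: SmI2 (8 equiv), HMPA, THF, rt → 60 °C; aq. NH4Cl
Reagents that add atoms: none
Why: Markó–Lam deoxygenation: single-electron transfer to the toluate, C–O fragmentation to a secondary radical and reduction/protonation erase the relay center, while the benzylic silyl ether is not a leaving group.

**Step 14**
Reactants: 33 (1R)-1-(TBSO)-1-{4-[3-(TBSO)-5-(oct-6-yn-1-yl)phenoxy]-3,5-bis(TBSO)phenyl}dec-8-yne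
Product: 34 (R)-22-membered cycloalkyne: rings A and B joined by the diaryl ether and by the chain CH(OTBS)-(CH2)6-C≡C-(CH2)5, all three phenols as TBS ethers
Conditions: [Mo(≡CC6H4OMe-4)(OSiPh3)3] (5 mol %), 5 Å MS, PhMe (2 mM), 80 °C
Reagents that add atoms: none
Why: Ring-closing alkyne metathesis of the two methyl-capped alkynes, driven by trapping of but-2-yne in the sieves; the catalyst tolerates silyl and aryl ethers.

**Step 15**
Reactants: 34 (R)-22-membered cycloalkyne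
Product: 35 (R,Z)-cycloalkene, the tetrakis-TBS ether of the target
Conditions: H2 (1 atm), Pd/CaCO3 poisoned with Pb(OAc)2, quinoline, EtOAc, rt
Reagents that add atoms: none
Why: Lindlar syn semi-hydrogenation delivers only the Z-alkene.

**Step 16**
Reactants: 35 (R,Z)-cycloalkene tetrakis-TBS ether
Product: 36 target, (R,Z)-macrocyclic triphenol carbinol
Conditions: (n-Bu)4NF, AcOH, THF, 0 °C → rt
Reagents that add atoms: none
Why: Buffered fluoride desilylation frees the three phenols and the carbinol without acid, so the benzylic (R)-center cannot ionize.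

**Compound list**
1 | syringaldehyde | COc1cc(C=O)cc(OC)c1O | starting material
2 | 4-[(E)-1,2-dichloroethenyloxy]-3,5-dimethoxybenzaldehyde | COc1cc(C=O)cc(OC)c1O/C(Cl)=C\Cl | intermediate
3 | 4-[(E)-1,2-dichloroethenyloxy]-3,5-dihydroxybenzaldehyde | Oc1cc(C=O)cc(O)c1O/C(Cl)=C\Cl | intermediate (not isolated)
4 | 2-[(E)-1,2-dichloroethenyloxy]-5-(1,3-dithian-2-yl)benzene-1,3-diol | Oc1cc(C2SCCCS2)cc(O)c1O/C(Cl)=C\Cl | intermediate
5 | 2-{4-[(E)-1,2-dichloroethenyloxy]-3,5-bis(TBSO)phenyl}-1,3-dithiane | CC(C)(C)[Si](C)(C)Oc1cc(C2SCCCS2)cc(O[Si](C)(C)C(C)(C)C)c1O/C(Cl)=C\Cl | intermediate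
6 | 2-[4-(chloroethynyloxy)-3,5-bis(TBSO)phenyl]-1,3-dithiane | CC(C)(C)[Si](C)(C)Oc1cc(C2SCCCS2)cc(O[Si](C)(C)C(C)(C)C)c1OC#CCl | intermediate (not isolated)
7 | dilithio species: lithium acetylide of 8 also lithiated at dithiane C2 | CC(C)(C)[Si](C)(C)Oc1cc(C2([Li])SCCCS2)cc(O[Si](C)(C)C(C)(C)C)c1OC#C[Li] | intermediate (not isolated)
8 | 2-[4-(ethynyloxy)-3,5-bis(TBSO)phenyl]-1,3-dithiane | CC(C)(C)[Si](C)(C)Oc1cc(C2SCCCS2)cc(O[Si](C)(C)C(C)(C)C)c1OC#C | intermediate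
9 | 1-propynyllithium | [Li]C#CC | starting material
10 | 1-bromo-5-chloropentane | ClCCCCCBr | starting material
11 | 8-chlorooct-2-yne | CC#CCCCCCCl | intermediate
12 | 3-ethoxycyclobut-2-en-1-one | CCOC1=CC(=O)C1 | starting material
13 | oct-6-yn-1-ylmagnesium chloride | CC#CCCCCC[Mg]Cl | intermediate (not isolated)
14 | chloromagnesium 3-ethoxy-1-(oct-6-yn-1-yl)cyclobut-2-en-1-olate | CCOC1=CC(CCCCCC#CC)(O[Mg]Cl)C1 | intermediate (not isolated)
15 | 3-(oct-6-yn-1-yl)cyclobut-2-en-1-one | CC#CCCCCCC1=CC(=O)C1 | intermediate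
16 | 3-methylideneundec-1-en-9-yn-1-one (vinylketene) | O=C=CC(=C)CCCCCC#CC | intermediate (not isolated)
17 | 3-[4-(1,3-dithian-2-yl)-2,6-bis(TBSO)phenoxy]-4-(dec-1-en-8-yn-2-yl)cyclobut-2-en-1-one | O=C1C=C(Oc2c(O[Si](C)(C)C(C)(C)C)cc(cc2O[Si](C)(C)C(C)(C)C)C2SCCCS2)C1C(=C)CCCCCC#CC | intermediate (not isolated)
18 | dienylketene from ring opening of 17 | O=C=CC(Oc1c(O[Si](C)(C)C(C)(C)C)cc(cc1O[Si](C)(C)C(C)(C)C)C1SCCCS1)=CC(=C)CCCCCC#CC | intermediate (not isolated)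
19 | 3-[4-(1,3-dithian-2-yl)-2,6-bis(TBSO)phenoxy]-5-(oct-6-yn-1-yl)cyclohexa-2,4-dien-1-one | O=C1CC(CCCCCC#CC)=CC(Oc2c(O[Si](C)(C)C(C)(C)C)cc(cc2O[Si](C)(C)C(C)(C)C)C2SCCCS2)=C1 | intermediate (not isolated)
20 | 3-[4-(1,3-dithian-2-yl)-2,6-bis(TBSO)phenoxy]-5-(oct-6-yn-1-yl)phenol | CC#CCCCCCc1cc(O)cc(Oc2c(O[Si](C)(C)C(C)(C)C)cc(cc2O[Si](C)(C)C(C)(C)C)C2SCCCS2)c1 | intermediate (not isolated)
21 | 2-{4-[3-(TBSO)-5-(oct-6-yn-1-yl)phenoxy]-3,5-bis(TBSO)phenyl}-1,3-dithiane | CC#CCCCCCc1cc(O[Si](C)(C)C(C)(C)C)cc(Oc2c(O[Si](C)(C)C(C)(C)C)cc(cc2O[Si](C)(C)C(C)(C)C)C2SCCCS2)c1 | intermediate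
22 | 6-chlorohex-2-yne | CC#CCCCCl | starting material
23 | (S)-epichlorohydrin | ClC[C@@H]1CO1 | starting material
24 | hex-4-yn-1-ylmagnesium chloride | CC#CCCC[Mg]Cl | intermediate (not isolated)
25 | (S)-1-chloronon-7-yn-2-ol | ClC[C@@H](O)CCCCC#CC | intermediate (not isolated)
26 | (S)-2-(hept-5-yn-1-yl)oxirane | CC#CCCCC[C@H]1CO1 | intermediate
27 | 2-lithio derivative of 21 | CC#CCCCCCc1cc(O[Si](C)(C)C(C)(C)C)cc(Oc2c(O[Si](C)(C)C(C)(C)C)cc(cc2O[Si](C)(C)C(C)(C)C)C2([Li])SCCCS2)c1 | intermediate (not isolated)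
28 | (2S)-1-(2-{4-[3-(TBSO)-5-(oct-6-yn-1-yl)phenoxy]-3,5-bis(TBSO)phenyl}-1,3-dithian-2-yl)non-7-yn-2-ol | CC#CCCCCCc1cc(O[Si](C)(C)C(C)(C)C)cc(Oc2c(O[Si](C)(C)C(C)(C)C)cc(cc2O[Si](C)(C)C(C)(C)C)C2(C[C@@H](O)CCCCC#CC)SCCCS2)c1 | intermediate
29 | (3S)-3-hydroxy-1-{4-[3-(TBSO)-5-(oct-6-yn-1-yl)phenoxy]-3,5-bis(TBSO)phenyl}dec-8-yn-1-one | CC#CCCCCCc1cc(O[Si](C)(C)C(C)(C)C)cc(Oc2c(O[Si](C)(C)C(C)(C)C)cc(cc2O[Si](C)(C)C(C)(C)C)C(=O)C[C@@H](O)CCCCC#CC)c1 | intermediate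
30 | hemiacetal of the C3 hydroxyl of 29 with 4-methylbenzaldehyde | CC#CCCCCCc1cc(O[Si](C)(C)C(C)(C)C)cc(Oc2c(O[Si](C)(C)C(C)(C)C)cc(cc2O[Si](C)(C)C(C)(C)C)C(=O)C[C@@H](OC(O)c3ccc(C)cc3)CCCCC#CC)c1 | intermediate (not isolated)
31 | (1R,3S)-1-hydroxy-1-{4-[3-(TBSO)-5-(oct-6-yn-1-yl)phenoxy]-3,5-bis(TBSO)phenyl}dec-8-yn-3-yl 4-methylbenzoate | CC#CCCCCCc1cc(O[Si](C)(C)C(C)(C)C)cc(Oc2c(O[Si](C)(C)C(C)(C)C)cc(cc2O[Si](C)(C)C(C)(C)C)[C@H](O)C[C@@H](OC(=O)c3ccc(C)cc3)CCCCC#CC)c1 | intermediate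
32 | (1R,3S)-1-(TBSO)-1-{4-[3-(TBSO)-5-(oct-6-yn-1-yl)phenoxy]-3,5-bis(TBSO)phenyl}dec-8-yn-3-yl 4-methylbenzoate | CC#CCCCCCc1cc(O[Si](C)(C)C(C)(C)C)cc(Oc2c(O[Si](C)(C)C(C)(C)C)cc(cc2O[Si](C)(C)C(C)(C)C)[C@H](O[Si](C)(C)C(C)(C)C)C[C@@H](OC(=O)c3ccc(C)cc3)CCCCC#CC)c1 | intermediate
33 | (1R)-1-(TBSO)-1-{4-[3-(TBSO)-5-(oct-6-yn-1-yl)phenoxy]-3,5-bis(TBSO)phenyl}dec-8-yne | CC#CCCCCCc1cc(O[Si](C)(C)C(C)(C)C)cc(Oc2c(O[Si](C)(C)C(C)(C)C)cc(cc2O[Si](C)(C)C(C)(C)C)[C@H](O[Si](C)(C)C(C)(C)C)CCCCCCC#CC)c1 | intermediate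
34 | (R)-22-membered cycloalkyne, tetrakis-TBS ether | CC(C)(C)[Si](C)(C)Oc1cc2cc(c1)Oc1c(O[Si](C)(C)C(C)(C)C)cc(cc1O[Si](C)(C)C(C)(C)C)[C@H](O[Si](C)(C)C(C)(C)C)CCCCCCC#CCCCCC2 | intermediate
35 | (R,Z)-cycloalkene, tetrakis-TBS ether of the target | CC(C)(C)[Si](C)(C)Oc1cc2cc(c1)Oc1c(O[Si](C)(C)C(C)(C)C)cc(cc1O[Si](C)(C)C(C)(C)C)[C@H](O[Si](C)(C)C(C)(C)C)CCCCCC/C=C\CCCCC2 | intermediate
36 | target CNP0316989.2, (R)-carbinol, Z-alkene | Oc1cc2cc(c1)Oc1c(O)cc(cc1O)[C@H](O)CCCCCC/C=C\CCCCC2 | target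

**Step count**
Total: 16 steps. Longest linear sequence: 13 steps (1–4, 7, 9–16, from syringaldehyde).

**Three steps most likely to fail**

Step 7 (benzannulation): the terminal aryl ynol ether 8 is hindered by two ortho silyl ethers and may polymerize during the long heating needed to open 15. The fallback sets out from 11 and 8 and makes the same vinylketene 16 at low temperature by 1,4-dehydrochlorination instead of electrocyclic opening. Grignard reagent 13 with CuI adds syn to ethyl but-2-ynoate at −78 °C to give ethyl (E)-3-methylundec-2-en-9-ynoate F2. LiOH gives (E)-3-methylundec-2-en-9-ynoic acid F3, and (COCl)2 gives (E)-3-methylundec-2-en-9-ynoyl chloride F4. Et3N added to F4 and 8 in CH2Cl2 at 0 °C generates 16 in the presence of the ynol ether, and brief warming completes the cascade. The route is rejoined at phenol 20, which is silylated to 21 as before.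

Step 13 (deoxygenation): the secondary radical could cyclize onto the alkyne, or SmI2/HMPA could attack other groups. The fallback sets out from 32 and uses a tin-hydride radical chain on a thiocarbonyl derivative. i-Bu2AlH at −78 °C removes the toluate to give (1R,3S)-1-(TBSO)-1-{4-[3-(TBSO)-5-(oct-6-yn-1-yl)phenoxy]-3,5-bis(TBSO)phenyl}dec-8-yn-3-ol F5. 1,1'-Thiocarbonyldiimidazole gives O-[(1R,3S)-1-(TBSO)-1-{4-[3-(TBSO)-5-(oct-6-yn-1-yl)phenoxy]-3,5-bis(TBSO)phenyl}dec-8-yn-3-yl] 1H-imidazole-1-carbothioate F6. Bu3SnH/AIBN in PhMe at 80 °C (Barton–McCombie) then gives 33, where the route is rejoined.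

Step 2 (demethylation/dithioacetalization): BBr3 or the thiol could attack the dichlorovinyl ether. The fallback sets out from 1 and inverts the order, relying on phenol acidity instead. BBr3 demethylates 1 to 3,4,5-trihydroxybenzaldehyde F1. Its 4-OH, the most acidic because it is para to the formyl group, is etherified selectively with trichloroethylene and K2CO3 (1 equiv) to give 3, now isolated. HS(CH2)3SH with BF3·OEt2 then gives 4, where the route is rejoined.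

**Further compounds**
F1 | step 2 | 3,4,5-trihydroxybenzaldehyde | O=Cc1cc(O)c(O)c(O)c1
F2 | step 7 | ethyl (E)-3-methylundec-2-en-9-ynoate | CCOC(=O)/C=C(\C)CCCCCC#CC
F3 | step 7 | (E)-3-methylundec-2-en-9-ynoic acid | OC(=O)/C=C(\C)CCCCCC#CC
F4 | step 7 | (E)-3-methylundec-2-en-9-ynoyl chloride | ClC(=O)/C=C(\C)CCCCCC#CC
F5 | step 13 | (1R,3S)-1-(TBSO)-1-{4-[3-(TBSO)-5-(oct-6-yn-1-yl)phenoxy]-3,5-bis(TBSO)phenyl}dec-8-yn-3-ol | CC#CCCCCCc1cc(O[Si](C)(C)C(C)(C)C)cc(Oc2c(O[Si](C)(C)C(C)(C)C)cc(cc2O[Si](C)(C)C(C)(C)C)[C@H](O[Si](C)(C)C(C)(C)C)C[C@@H](O)CCCCC#CC)c1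
F6 | step 13 | O-[(1R,3S)-1-(TBSO)-1-{4-[3-(TBSO)-5-(oct-6-yn-1-yl)phenoxy]-3,5-bis(TBSO)phenyl}dec-8-yn-3-yl] 1H-imidazole-1-carbothioate | CC#CCCCCCc1cc(O[Si](C)(C)C(C)(C)C)cc(Oc2c(O[Si](C)(C)C(C)(C)C)cc(cc2O[Si](C)(C)C(C)(C)C)[C@H](O[Si](C)(C)C(C)(C)C)C[C@@H](OC(=S)n3ccnc3)CCCCC#CC)c1
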